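## Analysis of the target

Target 14 is a hexasubstituted phloroglucinol: in ring A, C1 carries the (2R)-2-methylbutanoyl group, C2, C4 and C6 carry OH, and C3 and C5 carry the methylene bridges C7 and C7′, each of which ends at C3 of a 6-ethyl-4-hydroxy-5-methyl-2H-pyran-2-one (rings B and B′: O1, C2 carbonyl, C3, C4–OH, C5–Me, C6–Et). The only stereocentre is C2 of the butanoyl chain; it is R (CIP order C=O > ethyl > methyl > H), lies α to an aryl ketone and is therefore the one configurationally fragile atom, with no other stereocentre to relate it to. The molecule has five acidic OH groups (three phenols, two vinylogous acids) and an electron-rich arene, and its two aryl–CH2–pyranone bridges can fragment through quinone-methide-type intermediates under forcing acid or base, so harsh late steps and protecting-group removals are unattractive. The difficulty is not a single bond but the clean twofold assembly of unsymmetrical bridges (arene–CH2–pyranone, not arene–CH2–arene or pyranone–CH2–pyranone) on a fully substituted benzene, without scrambling and without loss of the stereocentre. The feature that invites the strategy: in each ring B the edge O1–C6(Et)=C5(Me) is the enol of pentan-3-one, and C2–C3–C4 is a malonyl unit whose central carbon C3 carries the bridge. Because each bridge sits ortho to a ring A hydroxyl, the atoms O(ring A)–C(aryl)–C(aryl)–C7–C3–C2 form a latent six-membered aryl lactone (a 2-oxochroman). The C2 carbonyl of ring B can therefore be stored on a ring A oxygen and handed over to the pentanone enol oxygen at the moment ring B is built.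

## Retrosynthetic reasoning

**14 ⇒ 13 (ring switch).** The O1–C2 bonds of rings B and B′ are cut and each C2 carbonyl is reconnected to an ortho oxygen of ring A. This gives 13, a bis(2-oxochroman) whose lactone α-carbons carry 2-methyl-3-oxopentanoyl chains. The cut is made here because it turns two free phenols and two pyranones into two activated aryl lactones. The phenols are masked without protecting groups, and the forward reaction is an isomerisation (13 and 14 have the same molecular formula). That reaction has to let the terminal enol oxygen of each chain displace the ring A phenoxide from the lactone carbonyl. It is downhill because a 4-hydroxy-2-pyranone replaces a plain aryl ester.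

**13 ⇒ 12 + two molecules of 11 (C4–C5 of each pyranone).** Cutting C4–C5 in both arms separates the bis(acid chloride) 12 from two molecules of the silyl enol ether 11 of pentan-3-one 10. The ketone is symmetrical, so there is only one enol ether and no regiochemical question. Each pyranone then draws C5, C6, the methyl and the ethyl group from one molecule of a cheap C5 ketone. The forward reaction has to acylate 11 at carbon, once at each acid chloride. Steps 13 ⇒ 12 and 14 ⇒ 13 are run as one operation, which is the key step.

**12 ⇒ 9 (functional group interconversion).** The acid chlorides come from the bis-lactone diacid 9 under neutral conditions.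

**9 ⇒ 8 ⇒ 4 + two molecules each of 5 and 6 (lactone C–O bonds and both aryl–CH2 bonds).** Opening both lactones onto 2,2-dimethyl-1,3-dioxane-4,6-dione rings gives 8. Cutting the ring A–CH2 bonds then leads to the acylphloroglucinol 4 and two molecules of the alkylidene 7, each of which forms from formaldehyde 5 and Meldrum's acid 6. The arene reacts only as a nucleophile towards one defined electrophile, so homo-bridging of pyranones cannot occur; no pyranone exists yet.

**4 ⇒ 2 + 3 (aryl–acyl bond).** Friedel–Crafts disconnection gives phloroglucinol 2 and the acid chloride 3 of the enantiopure acid 1. The stereocentre is bought, not made.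

**11 ⇒ 10.** Silylation of the ketone.

In short, the key step and its precursor are a twofold ring-switching pyranone annulation of the bis(2-oxochroman-3-carbonyl chloride) 12, made in the flask from 9, with two molecules of the silyl enol ether 11.

## Alternatives that were turned down

**Alternative 1:** the textbook disconnection at the methylene bridges.
- Disconnection: 4 plus two molecules of the preformed pyranone 6-ethyl-4-hydroxy-5-methyl-2H-pyran-2-one A1 plus two molecules of formaldehyde 5.
- Forward key step: A1 and 5 give the methide 6-ethyl-5-methyl-3-methylidenepyran-2,4-dione A2, which C3 and C5 of 4 trap.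
- Why turned down: A2 is formed in the presence of competing carbon nucleophiles (A1 itself, the two free positions of 4, and the remaining free position once one bridge is in place). Bridging is therefore statistical, and the symmetrical dimer 3,3′-methylenebis(6-ethyl-4-hydroxy-5-methyl-2H-pyran-2-one) A3 and arene–CH2–arene dimers are built-in side channels. The bridges, once formed, can also exchange under the same conditions. A1 has to be made separately, so the step count is no lower than that of the chosen route. The disconnection is kept only as the fallback of the key step.

**Alternative 2:** aryne C–O insertion at C1/C2 of ring A.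
- Disconnection: the acyl group at C1 and the hydroxyl at C2 are removed together. This leads to acid 1 and the aryne A5 (4,6-dimethoxy-3,5-bis[(6-ethyl-4-methoxy-5-methyl-2-oxopyran-3-yl)methyl]benzyne), generated from the ortho-silyl aryl triflate A4.
- Forward key step: the carboxylate oxygen adds to the aryne carbon remote from the C6 methoxy group (inductive control by the alkoxy group beside the triple bond). The resulting aryl anion at C1 takes over the acyl group, so that the acyl group and the new oxygen end up ortho to each other with the correct regiochemistry.
- Why turned down: A4 already contains both pyranones, both bridges and a pentasubstituted arene, so the key step adds only five carbons and one oxygen to a precursor about as hard as the target. Every acidic OH must be capped, or the aryl anion is protonated before the acyl shift. Removing four methyl ethers afterwards needs strong Lewis acid, which threatens the α-stereocentre and the bridges. The route to A4 would be several times longer than the whole chosen route.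

**Alternative 3:** de novo construction of ring A.
- Disconnection: the C2–C3 and C5–C6 bonds of ring A, giving the symmetrical ketone 1,5-bis(6-ethyl-4-hydroxy-5-methyl-2-oxopyran-3-yl)pentan-3-one A6 and the acylmalonate diethyl 2-[(2R)-2-methylbutanoyl]propanedioate A7.
- Forward key step: a double Claisen condensation of the two α-methylene groups of A6 with the two ester groups of A7 closes ring A, which then tautomerises to the aromatic triol of 14.
- Why turned down: ketones and malonyl electrophiles prefer to close at oxygen to give 4-hydroxy-2-pyranones; that is the reactivity the chosen route exploits. C,C-closure to a carbocycle therefore has to fight the intrinsic pathway. The strongly basic conditions meet two acidic pyranone OH groups and an enolisable stereocentre. A6 needs the pyranone first and a double Michael addition, so the sequence is longer.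

Key step: step 4

## Route

Assumption: (2R)-2-methylbutanoic acid 1 is bought as the single enantiomer. The lactone α-carbons of 9, 12 and 13 and the methyl-bearing chain carbons of 13 arise as epimer mixtures, are written without configuration, and become sp2 in step 4.

Remark on stoichiometry: steps 2 and 4 are twofold. Step 2 consumes two molecules each of 5 and 6, and step 4 consumes two molecules of 11. The second molecule is entered under "Reagents that add atoms" in each case.

Step 1
Reactants: 1 (2R)-2-methylbutanoic acid; 2 phloroglucinol (benzene-1,3,5-triol)
Product: 4 (2R)-2-methyl-1-(2,4,6-trihydroxyphenyl)butan-1-one, via (2R)-2-methylbutanoyl chloride 3 (not isolated)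
Conditions: (COCl)2, cat. DMF, CH2Cl2, 0 °C to rt; then 2, AlCl3 (4 equiv), PhNO2/CH2Cl2, 0 °C to rt; ice/1 M HCl
Reagents that add atoms: none
Why: Friedel–Crafts acylation of the threefold activated arene; the first acyl group deactivates the ring, so mono-acylation should result. The stereocentre comes from 1 and should be kept by working at or below room temperature, where ketene formation from 3 and enolisation of the aluminium-chelated ketone are slow.

Step 2
Reactants: 4 (2R)-2-methyl-1-(2,4,6-trihydroxyphenyl)butan-1-one; 5 formaldehyde (used as paraformaldehyde; two molecules are consumed); 6 Meldrum's acid (2,2-dimethyl-1,3-dioxane-4,6-dione; two molecules are consumed)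
Product: 9 5-hydroxy-6-[(2R)-2-methylbutanoyl]-2,8-dioxo-3,4,9,10-tetrahydro-2H,8H-pyrano[2,3-f]chromene-3,9-dicarboxylic acid, via methylidene Meldrum's acid 7 (not isolated), via bis(Meldrum's acid) adduct 8 (not isolated)
Conditions: 5 (2.2 equiv), 6 (2.2 equiv), Et3N (4 equiv), MeCN, 0 °C to rt; then CF3CO2H (excess), 50 °C
Reagents that add atoms: formaldehyde (the second molecule of 5, for the second bridge), C=O; Meldrum's acid (the second molecule of 6, for the second arm), CC1(C)OC(=O)CC(=O)O1
Why: Knoevenagel condensation of 5 with 6 gives the strongly electrophilic alkylidene 7, and two molecules of 7 add to the phenoxide of 4 through C3 and C5 (Michael-type Friedel–Crafts alkylation, the known three-component condensation of an electron-rich arene, an aldehyde and Meldrum's acid). As ammonium enolates the dioxanedione rings of 8 are inert, so both arms are in place before acidification lets the ortho-hydroxyls open them, with loss of two molecules of acetone, to the malonic half-ester lactones of 9. Lactonisation onto the other ortho-oxygen would not matter, because step 4 releases both lactone oxygens as phenols; the (R)-centre should survive because the ketone is part of a phenoxide-conjugated, hydrogen-bonded system that Et3N does not enolise at room temperature.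

Step 3
Reactants: 10 pentan-3-one
Product: 11 (Z)-3-(trimethylsilyloxy)pent-2-ene
Conditions: Me3SiOTf (1.1 equiv), Et3N (1.3 equiv), CH2Cl2, 0 °C; pentane extraction, distillation
Reagents that add atoms: trimethylsilyl trifluoromethanesulfonate, C[Si](C)(C)OS(=O)(=O)C(F)(F)F
Why: Soft enolisation and O-silylation of a ketone; 10 is symmetrical, so only one constitutional enol ether can form. The double-bond geometry (mainly Z expected) is of no consequence, because C2 of 11 becomes the sp2 carbon C5 of the pyranone.

Step 4
Reactants: 9 5-hydroxy-6-[(2R)-2-methylbutanoyl]-2,8-dioxo-3,4,9,10-tetrahydro-2H,8H-pyrano[2,3-f]chromene-3,9-dicarboxylic acid; 11 (Z)-3-(trimethylsilyloxy)pent-2-ene (two molecules are consumed, one for each arm)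
Product: 14 3,3′-{[2,4,6-trihydroxy-5-[(2R)-2-methylbutanoyl]-1,3-phenylene]bis(methylene)}bis(6-ethyl-4-hydroxy-5-methyl-2H-pyran-2-one) (CNP0174567.1), via bis(acid chloride) 12 (not isolated), via bis(diketone) bis-lactone 13 (not isolated)
Conditions: 1-chloro-N,N,2-trimethylprop-1-en-1-amine (2.2 equiv), CH2Cl2, 0 °C; then 11 (4 equiv), ZnCl2 (0.4 equiv, in Et2O), 0 °C to rt; then NaOAc/AcOH, THF/H2O, 40 °C; 1 M HCl work-up
Reagents that add atoms: (Z)-3-(trimethylsilyloxy)pent-2-ene (the second molecule of 11, which builds the second pyranone), C/C=C(/CC)O[Si](C)(C)C
Why: Proposed new method: each of the two malonic half-acid chlorides of 12, activated by ZnCl2, should C-acylate the nucleophilic C2 of one molecule of 11 with loss of chlorotrimethylsilane, forming the C4–C5 bond of each future pyranone and giving the 3,5-dioxo aryl ester 13; the closest known reaction types are the ZnCl2-catalysed C-acylation of ketone silyl enol ethers with acid chlorides to 1,3-diketones and the pyranone synthesis from silyl enol ethers and malonyl dichlorides, in which a second acyl chloride plays the part taken here by the aryl lactone. In the acetate buffer the terminal enol(ate) oxygen of each triketide arm should attack the lactone carbonyl in a 6-exo-trig addition–elimination; the tetrahedral intermediate expels the ring A phenoxide, so the O1–C2 bond of ring B or B′ is made while the 2-oxochroman ring is opened. Each pyranone is thus assembled by one intermolecular C–C bond formation followed by closure at oxygen onto a carbonyl already in place, and two rings, two C–C bonds and two C–O bonds arise in one operation from 9 and two molecules of 11. The driving force is the exchange of a plain aryl ester for the vinylogous acid of a 4-hydroxy-2-pyranone, with an acidic, ketone-conjugated phenol as leaving group. No stereocentre is created: the epimeric lactone α-carbons become C3 of the pyranones, so the diastereomer mixture of 9 converges, and the (R)-centre is not touched because nothing more basic than acetate and no strong protic acid is present. The step needs C- over O-acylation of 11, which zinc halide catalysis is known to favour, and attack at the acid chloride and not at the lactone carbonyls, which follows from their difference in electrophilicity. The one free phenol of 12 is hydrogen-bonded to the ketone and could reach an acid chloride of its own molecule only through a strained bridged ring; any O-silylation by excess 11 is reversed in the work-up.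

## Compound list

1 | (2R)-2-methylbutanoic acid | CC[C@@H](C)C(=O)O | starting material
2 | phloroglucinol (benzene-1,3,5-triol) | Oc1cc(O)cc(O)c1 | starting material
3 | (2R)-2-methylbutanoyl chloride | CC[C@@H](C)C(Cl)=O | intermediate
4 | (2R)-2-methyl-1-(2,4,6-trihydroxyphenyl)butan-1-one | CC[C@@H](C)C(=O)c1c(O)cc(O)cc1O | intermediate
5 | formaldehyde | C=O | starting material
6 | Meldrum's acid (2,2-dimethyl-1,3-dioxane-4,6-dione) | CC1(C)OC(=O)CC(=O)O1 | starting material
7 | methylidene Meldrum's acid (2,2-dimethyl-5-methylidene-1,3-dioxane-4,6-dione) | CC1(C)OC(=O)C(=C)C(=O)O1 | intermediate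
8 | 5,5′-{[2,4,6-trihydroxy-5-[(2R)-2-methylbutanoyl]-1,3-phenylene]bis(methylene)}bis(2,2-dimethyl-1,3-dioxane-4,6-dione) | CC[C@@H](C)C(=O)c1c(O)c(CC2C(=O)OC(C)(C)OC2=O)c(O)c(CC2C(=O)OC(C)(C)OC2=O)c1O | intermediate
9 | 5-hydroxy-6-[(2R)-2-methylbutanoyl]-2,8-dioxo-3,4,9,10-tetrahydro-2H,8H-pyrano[2,3-f]chromene-3,9-dicarboxylic acid (epimer mixture at C3 and C9) | CC[C@@H](C)C(=O)c1c(O)c2CC(C(=O)O)C(=O)Oc2c3CC(C(=O)O)C(=O)Oc13 | intermediate
10 | pentan-3-one | CCC(=O)CC | starting material
11 | (Z)-3-(trimethylsilyloxy)pent-2-ene | C/C=C(/CC)O[Si](C)(C)C | intermediate
12 | 5-hydroxy-6-[(2R)-2-methylbutanoyl]-2,8-dioxo-3,4,9,10-tetrahydro-2H,8H-pyrano[2,3-f]chromene-3,9-dicarbonyl dichloride | CC[C@@H](C)C(=O)c1c(O)c2CC(C(Cl)=O)C(=O)Oc2c3CC(C(Cl)=O)C(=O)Oc13 | intermediate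
13 | 5-hydroxy-6-[(2R)-2-methylbutanoyl]-3,9-bis(2-methyl-3-oxopentanoyl)-3,4,9,10-tetrahydro-2H,8H-pyrano[2,3-f]chromene-2,8-dione | CC[C@@H](C)C(=O)c1c(O)c2CC(C(=O)C(C)C(=O)CC)C(=O)Oc2c3CC(C(=O)C(C)C(=O)CC)C(=O)Oc13 | intermediate
14 | 3,3′-{[2,4,6-trihydroxy-5-[(2R)-2-methylbutanoyl]-1,3-phenylene]bis(methylene)}bis(6-ethyl-4-hydroxy-5-methyl-2H-pyran-2-one) | CCc1oc(=O)c(Cc2c(O)c(Cc3c(O)c(C)c(CC)oc3=O)c(O)c(C(=O)[C@H](C)CC)c2O)c(O)c1C | target

## Step count and risk

Total step count: 4. Longest linear sequence: 3 (steps 1, 2 and 4).

**Step 4 (key step, proposed new method).**
- What may go wrong: O-acylation of the silyl enol ether in place of C-acylation. Loss of HCl from the malonic half-acid chloride to a ketene that oligomerises before it is trapped. Intermolecular ester formation between released phenols and unreacted acid chloride if the ring switch starts before acylation is complete. Incomplete translactonisation of one arm, or acylation of only one of the two arms.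
- Why: the acid chloride carries an acidic α-hydrogen, and the cascade has not been shown on 3-acyl-2-oxochromans.
- Fallback (known chemistry only), from 4 and 11 back to 14: 11 is condensed with malonyl dichloride (Et2O, −78 °C to rt, the known pyranone synthesis from silyl enol ethers) to give 6-ethyl-4-hydroxy-5-methyl-2H-pyran-2-one F1. F1 (2 equiv) is then bridged to C3 and C5 of 4 with formaldehyde 5 (2 equiv as paraformaldehyde, catalytic amine base, CHCl3 or EtOH, rt) by in situ Knoevenagel condensation and conjugate addition. This gives up the ring switch and accepts the statistical control of methylene bridging.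

**Step 2.**
- What may go wrong: direct hydroxymethylation of 4 by formaldehyde, followed by arene–CH2–arene bridging, before the Knoevenagel acceptor has formed. Stopping at mono-alkylation if a lactone closes early and lowers the nucleophilicity of ring A. Decarboxylation of the malonic half-ester on warming, which would remove the carbon that becomes pyranone C4.
- Fallback, from 4 back to 9: twofold Rieche formylation of 4 (dichloromethyl methyl ether, TiCl4, CH2Cl2, 0 °C) gives 2,4,6-trihydroxy-5-[(2R)-2-methylbutanoyl]benzene-1,3-dicarbaldehyde F2. Knoevenagel condensation and lactonisation of F2 with two molecules of 6 (piperidinium acetate, EtOH, rt to 50 °C) gives 5-hydroxy-6-[(2R)-2-methylbutanoyl]-2,8-dioxo-2H,8H-pyrano[2,3-f]chromene-3,9-dicarboxylic acid F3. Hydrogenation of the two alkylidene-malonate double bonds of F3 (H2, Pd/C, THF, rt) gives 9. Here the bridge carbons enter at the aldehyde oxidation level, so no formaldehyde is present.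

**Step 1.**
- What may go wrong: erosion of enantiopurity, through ketene formation from the acid chloride or through Lewis-acid-promoted enolisation of the product ketone, and some O-acylation or diacylation.
- Fallback, from 1 and 2 back to 4: 1 is converted through 3 into the N-methoxy-N-methylamide (2R)-N-methoxy-N,2-dimethylbutanamide F4 (MeNHOMe·HCl, pyridine, CH2Cl2, 0 °C). 2 is protected as 1,3,5-tris(methoxymethoxy)benzene F5 (chloromethyl methyl ether, i-Pr2NEt, CH2Cl2). F5 is lithiated between two directing groups (n-BuLi, THF, 0 °C) and acylated with F4 at −78 °C to rt, giving (2R)-2-methyl-1-[2,4,6-tris(methoxymethoxy)phenyl]butan-1-one F6. The acetals are removed (HCl, MeOH, rt) to give 4. The ketone is then formed from a stable tetrahedral intermediate at low temperature, without Lewis acid.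

## Further compounds

F1 | step 4 | 6-ethyl-4-hydroxy-5-methyl-2H-pyran-2-one | CCc1oc(=O)cc(O)c1C
F2 | step 2 | 2,4,6-trihydroxy-5-[(2R)-2-methylbutanoyl]benzene-1,3-dicarbaldehyde | CC[C@@H](C)C(=O)c1c(O)c(C=O)c(O)c(C=O)c1O
F3 | step 2 | 5-hydroxy-6-[(2R)-2-methylbutanoyl]-2,8-dioxo-2H,8H-pyrano[2,3-f]chromene-3,9-dicarboxylic acid | CC[C@@H](C)C(=O)c1c(O)c2C=C(C(=O)O)C(=O)Oc2c3C=C(C(=O)O)C(=O)Oc13
F4 | step 1 | (2R)-N-methoxy-N,2-dimethylbutanamide | CC[C@@H](C)C(=O)N(C)OC
F5 | step 1 | 1,3,5-tris(methoxymethoxy)benzene | COCOc1cc(OCOC)cc(OCOC)c1
F6 | step 1 | (2R)-2-methyl-1-[2,4,6-tris(methoxymethoxy)phenyl]butan-1-one | CC[C@@H](C)C(=O)c1c(OCOC)cc(OCOC)cc1OCOC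
A1 | alternative 1 | 6-ethyl-4-hydroxy-5-methyl-2H-pyran-2-one | CCc1oc(=O)cc(O)c1C
A2 | alternative 1 | 6-ethyl-5-methyl-3-methylidenepyran-2,4-dione | CCC1=C(C)C(=O)C(=C)C(=O)O1
A3 | alternative 1 | 3,3′-methylenebis(6-ethyl-4-hydroxy-5-methyl-2H-pyran-2-one) | CCc1oc(=O)c(Cc2c(O)c(C)c(CC)oc2=O)c(O)c1C
A4 | alternative 2 | 2,4-bis[(6-ethyl-4-methoxy-5-methyl-2-oxo-2H-pyran-3-yl)methyl]-3,5-dimethoxy-6-(trimethylsilyl)phenyl trifluoromethanesulfonate | C[Si](C)(C)c1c(OC)c(Cc2c(OC)c(C)c(CC)oc2=O)c(OC)c(Cc2c(OC)c(C)c(CC)oc2=O)c1OS(=O)(=O)C(F)(F)F
A5 | alternative 2 | 4,6-dimethoxy-3,5-bis[(6-ethyl-4-methoxy-5-methyl-2-oxo-2H-pyran-3-yl)methyl]benzyne | COC1=C(Cc2c(OC)c(C)c(CC)oc2=O)C(OC)=C(Cc2c(OC)c(C)c(CC)oc2=O)C#C1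
A6 | alternative 3 | 1,5-bis(6-ethyl-4-hydroxy-5-methyl-2-oxo-2H-pyran-3-yl)pentan-3-one | CCc1oc(=O)c(CCC(=O)CCc2c(O)c(C)c(CC)oc2=O)c(O)c1C
A7 | alternative 3 | diethyl 2-[(2R)-2-methylbutanoyl]propanedioate | CC[C@@H](C)C(=O)C(C(=O)OCC)C(=O)OCC
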